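All runs stem from a simulated flask for an exercise, and the scatter is random.

**Follow D.** You want two ends. The substrate E is no help: dusk shows 0% of it at 15.0 min. The steps thought possible are E → D, Z → J, D + J → L and E + Q → X, so you follow D, formed on the way, as it meets J, formed from the reagent Z, and gives the product L; Q is a further species in the flask, and X another product.

the same everywhere: E 43 mM
- dusk: Z 44 mM; Q 0.86 mM; run made earlier
- midnight: Z 52 mM; Q 0.86 mM; run made earlier
- west: Z 41.0 mM; Q 0.860 mM; time 20 min
- north: Z 61.0 mM; Q 0.860 mM; time 20 min

| run | time / min | D / % | L / % | E / % |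
|---|---|---|---|---|
| dusk | 1.00 | 76.4 | 0.5 | 21.5 |
| dusk | 2.50 | 93.6 | 1.4 | 1.8 |
| dusk | 6.00 | 88.3 | 9.6 | 0.2 |
| dusk | 15.0 | 63.7 | 33.9 | 0 |
| midnight | 2.00 | 92.0 | 2.0 | 4.6 |
| midnight | 5.00 | 90.2 | 8.3 | 0.5 |
| midnight | 10.0 | 74.0 | 24.5 | 0.2 |
| midnight | 15.0 | 58.7 | 38.9 | 0 |

(standard deviation of a reading: 0.3 percentage points)

1. which of these there is most of at the end, counted by the E in it, west (D / L / E)
2. which of these there is most of at the end, counted by the E in it, north (D / L / E)
3. amount of the one of these that there is most of at the end, in percent of the E charged, west
4. amount of the one of these that there is most of at the end, in percent of the E charged, north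

**The sum.** At 15.0 min, the readings of D plus L give T = 97.6% in midnight and 97.6% in dusk. Now set the two runs against each other at that one time, so that time drops out. Let Z₀ be the Z charged.

**First extreme.** Suppose L's rate ignores D and follows Z₀. Then s, the mM of L per mM of Z₀, should match at equal times; the readings give 0.331 in dusk, 0.322 in midnight. Midnight's s was 0.203 at 10.0 min; stepped on evenly, it gives an estimate of 0.441 at 20 min. That puts L at 42.0% in west and 62.5% in north.

**Second extreme.** Suppose L's rate is proportional to D and to Z₀, so that D decays pseudo-first-order. Then ln(T/D)/Z₀ should match at equal times; the readings give 0.00970 /mM in dusk, 0.00978 /mM in midnight. Midnight gave 0.00532 /mM at 10.0 min, so the even step gives 0.0142 /mM at 20 min. This is G, the thinning number: ln(T/D) per mM of Z₀ at a fixed time. The estimate for west is then D at 54.5% and L at 43.1%; for north it is D at 41.0% and L at 56.6%.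

**Between them.** If J can wait for D, L's rate falls with D, but less than in proportion, so the flask should lie between the extremes. They part by 1.1 percentage points in west and 5.9 points in north. Either way, D leads in west and L in north. The two runs differ more in s than in G, so I lean to the second extreme.

The forecast gives D at 57.5% in west and L at 59.5% in north, holding that “J is trapped quickly by D”.

**The flasks.** West holds 55.4% of D and 42.7% of L; north holds 57.8% of L and 40.2% of D.

    E → D (k = 1.50 /min)
    Z → J (k = 0.0710 /min)
    D + J → L (k = 2.70 /M/min)
    E + Q → X (k = 140 /M/min)

**Less Z.** Read back from these ends, G is 0.0138 /mM in west and 0.0145 /mM in north. Now take a neighbour: north recharged with 37 mM of Z, read at the same time. My G gives D at 57.7%, still ahead of L at 39.9%. That neighbour holds 58.9% of D and 39.2% of L at 20.0 min.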